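**Retrosynthetic overview**

1. The target is the desilylated form of its triisopropylsilyl ether, which is cut at C2'–C3' into a 2-(chroman-2-yl)ethyl tosylate and a C3'–C12' Grignard reagent (Li2CuCl4 coupling).
2. The C3'–C12' bromide is cut at C5'–C6' into (R)-citronellyl tosylate (source of C8') and the Grignard reagent of silylated (S)-3-bromo-2-methylpropan-1-ol (source of C4').
3. The tosylate comes from a methyl chroman-2-ylacetate, made from an ortho-(3-methylbut-3-enyl)phenol, CO and methanol. Oxypalladation forms O1–C2 and closes the dihydropyran ring B, the only ring formed (benzene ring A comes from 2-methylhydroquinone); carbonylation forms C1'–C2'.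
4. The strategy rests on C2 being a quaternary carbon bonded to O1, C3, a methyl group and the C1' methylene. Attack of O1 on a 1,1-disubstituted alkene therefore gives a Pd–C1' alkyl with no β-hydrogen, which can only be intercepted by CO.
5. The phenol precursor comes from 2-methylhydroquinone by O4-silylation, ortho-formylation, Wittig enone formation, hydrogenation and methylenation.

Key step: step 6

**Remarks and assumptions**

- Locants: chroman O1, C2–C4, C4a, C5–C8, C8a; side chain C1'–C12'.
- (S)-3-Bromo-2-methylpropan-1-ol, the commercial C4 building block derived from methyl (R)-3-hydroxy-2-methylpropanoate, is used directly. Its CH2Br carbon becomes C5' and its carbinol carbon C3', which gives the required 4'R centre.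
- The C2 descriptor is S in the ester, alcohol and tosylate and R in the final compounds for the same spatial arrangement, because the oxygenated two-carbon arm outranks C3 and the alkyl side chain does not. Likewise the R centre of citronellol becomes 8'S only through a ranking change.
- The ligand (S,S)-Bn-BOXAX, (S)-2,2'-bis[(4S)-4-benzyl-4,5-dihydro-1,3-oxazol-2-yl]-1,1'-binaphthalene, is treated as an available ligand and not counted in the steps. Commercial (R)-citronellol is assumed to be of high enantiomeric purity.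

**Route**

Step 1
Reactants: 1 2-methylhydroquinone
Product: 2 2-methyl-4-[(triisopropylsilyl)oxy]phenol
Conditions: TIPSCl (1.0 equiv), imidazole (2.2 equiv), DMF, 0 °C → rt
Reagents that add atoms: chlorotriisopropylsilane, CC(C)[Si](Cl)(C(C)C)C(C)C
Why: Imidazole-mediated silyl ether formation with the silyl chloride as limiting reagent should occur at O4, whose two ortho positions carry hydrogen, in preference to the hydroxyl flanked by the methyl group; minor bis-silyl ether and regioisomer are removed by chromatography.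

Step 2
Reactants: 2 2-methyl-4-[(triisopropylsilyl)oxy]phenol
Product: 3 2-hydroxy-3-methyl-5-[(triisopropylsilyl)oxy]benzaldehyde
Conditions: MgCl2 (2 equiv), Et3N (4 equiv), (CH2O)n (6 equiv), MeCN, reflux; dilute HCl work-up
Reagents that add atoms: paraformaldehyde (as formaldehyde), C=O
Why: Casnati–Skattebøl ortho-formylation: the magnesium phenoxide directs formaldehyde to the single free ortho position and a second formaldehyde acts as hydride acceptor, while the aryl silyl ether is inert to MgCl2/Et3N.

Step 3
Reactants: 3 2-hydroxy-3-methyl-5-[(triisopropylsilyl)oxy]benzaldehyde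
Product: 4 (E)-4-{2-hydroxy-3-methyl-5-[(triisopropylsilyl)oxy]phenyl}but-3-en-2-one
Conditions: Ph3P=CHC(O)CH3 (1.3 equiv), toluene, 80 °C
Reagents that add atoms: 1-(triphenyl-λ5-phosphanylidene)propan-2-one, CC(=O)C=P(c1ccccc1)(c1ccccc1)c1ccccc1
Why: Wittig olefination with a stabilised acylmethylene ylide under neutral conditions should give the (E)-enone and avoids the aqueous hydroxide of an aldol condensation, which would endanger the aryl silyl ether.

Step 4
Reactants: 4 (E)-4-{2-hydroxy-3-methyl-5-[(triisopropylsilyl)oxy]phenyl}but-3-en-2-one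
Product: 5 4-{2-hydroxy-3-methyl-5-[(triisopropylsilyl)oxy]phenyl}butan-2-one
Conditions: H2 (1 atm), Pd/C (10 wt %), EtOAc, rt
Reagents that add atoms: none
Why: Heterogeneous catalytic hydrogenation reduces the conjugated C=C bond much faster than the ketone or the arene; partial existence of the product as its cyclic hemiketal does not matter for the next step.

Step 5
Reactants: 5 4-{2-hydroxy-3-methyl-5-[(triisopropylsilyl)oxy]phenyl}butan-2-one
Product: 6 2-methyl-6-(3-methylbut-3-en-1-yl)-4-[(triisopropylsilyl)oxy]phenol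
Conditions: Ph3PCH3Br (3.0 equiv), n-BuLi (2.9 equiv), THF, 0 °C; then 5, 0 °C → rt
Reagents that add atoms: methyltriphenylphosphonium bromide, C[P+](c1ccccc1)(c1ccccc1)c1ccccc1.[Br-]
Why: Wittig methylenation with excess ylide, in which the first equivalent deprotonates the phenol and the remainder olefinates the methyl ketone, as is usual for ortho-hydroxyaryl butanones; no alkoxide base is present that could cleave the silyl ether.

Step 6
Reactants: 6 2-methyl-6-(3-methylbut-3-en-1-yl)-4-[(triisopropylsilyl)oxy]phenol, 7 carbon monoxide, 8 methanol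
Product: 11 methyl 2-{(2S)-2,8-dimethyl-6-[(triisopropylsilyl)oxy]chroman-2-yl}acetate, via alkylpalladium trifluoroacetate 9 (not isolated), via acylpalladium trifluoroacetate 10 (not isolated)
Conditions: Pd(OCOCF3)2 (5 mol %), (S,S)-Bn-BOXAX (20 mol %), p-benzoquinone (4 equiv), CO (1 atm), MeOH, rt
Reagents that add atoms: carbon monoxide 7, [C-]#[O+]; methanol 8, CO
Why: Divalent palladium carrying the chiral bis(oxazoline) binds the 1,1-disubstituted alkene, and the phenol oxygen adds to its internal carbon in a 6-exo-trig oxypalladation that closes ring B through O1–C2 and gives the Pd–C1' alkyl 9. Because C2 bears no hydrogen, β-hydride elimination is impossible, so 9 inserts CO to the acyl complex 10, which methanol cleaves to the ester (C1'–C2' bond) with release of zerovalent palladium that p-benzoquinone reoxidises. The closest known reaction type is the enantioselective domino Wacker cyclisation/carbonylation/methoxylation of 2-(3-methylbut-3-enyl)phenols with Pd(OCOCF3)2 and BOXAX ligands. The C2 stereocentre is set by the ligand, whose axially chiral binaphthyl-bis(oxazoline) pocket differentiates the two alkene faces during oxypalladation; the (S,S)-ligand is the enantiomer expected to give the (S)-acetate, and its mirror image would be taken if the sense were found reversed. The step needs exo attack over 7-endo attack, secured by the 1,1-disubstitution that directs oxygen to the tertiary carbon, and carbonylation over protodepalladation or phenol oxidation, secured by the fully substituted C2, the CO atmosphere and the para-silyloxy group that blocks quinone formation.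

Step 7
Reactants: 11 methyl 2-{(2S)-2,8-dimethyl-6-[(triisopropylsilyl)oxy]chroman-2-yl}acetate
Product: 12 2-{(2S)-2,8-dimethyl-6-[(triisopropylsilyl)oxy]chroman-2-yl}ethan-1-ol
Conditions: i-Bu2AlH (2.5 equiv), CH2Cl2, −78 → 0 °C; aqueous Rochelle salt work-up
Reagents that add atoms: none
Why: Hydride reduction of the ester to the primary alcohol with i-Bu2AlH, which leaves the aryl silyl ether and the quaternary C2 stereocentre untouched.

Step 8
Reactants: 12 2-{(2S)-2,8-dimethyl-6-[(triisopropylsilyl)oxy]chroman-2-yl}ethan-1-ol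
Product: 13 2-{(2S)-2,8-dimethyl-6-[(triisopropylsilyl)oxy]chroman-2-yl}ethyl 4-methylbenzenesulfonate
Conditions: TsCl (1.3 equiv), Et3N, DMAP (cat.), CH2Cl2, 0 °C → rt
Reagents that add atoms: 4-methylbenzenesulfonyl chloride, Cc1ccc(S(=O)(=O)Cl)cc1
Why: Tosylation of the only free hydroxyl, an unhindered primary alcohol, installs the leaving group for the later sp3–sp3 coupling.

Step 9
Reactants: 14 (R)-citronellol
Product: 15 (R)-3,7-dimethyloct-6-en-1-yl 4-methylbenzenesulfonate
Conditions: TsCl (1.2 equiv), pyridine, CH2Cl2, 0 °C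
Reagents that add atoms: 4-methylbenzenesulfonyl chloride, Cc1ccc(S(=O)(=O)Cl)cc1
Why: Tosylation of the primary alcohol; the trisubstituted alkene and the stereocentre (the future C8') take no part.

Step 10
Reactants: 16 (S)-3-bromo-2-methylpropan-1-ol
Product: 17 (S)-(3-bromo-2-methylpropoxy)(tert-butyl)dimethylsilane
Conditions: TBSCl (1.1 equiv), imidazole (2 equiv), CH2Cl2, 0 °C → rt
Reagents that add atoms: tert-butylchlorodimethylsilane, CC(C)(C)[Si](C)(C)Cl
Why: Silyl ether formation masks the hydroxyl so that the bromide can be converted into a Grignard reagent; the stereocentre (the future C4') is not touched.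

Step 11
Reactants: 17 (S)-(3-bromo-2-methylpropoxy)(tert-butyl)dimethylsilane, 15 (R)-3,7-dimethyloct-6-en-1-yl 4-methylbenzenesulfonate
Product: 19 tert-butyldimethyl{[(2R,6S)-2,6,10-trimethylundec-9-en-1-yl]oxy}silane, via silyloxyalkyl Grignard reagent 18 (not isolated)
Conditions: 17, Mg turnings (I2 cat.), THF, reflux; then 15, Li2CuCl4 (5 mol %), THF, −78 °C → rt
Reagents that add atoms: none
Why: Magnesium insertion gives the γ-silyloxy Grignard reagent, and copper-catalysed Grignard–tosylate coupling (Fouquet–Schlosser type, Li2CuCl4) forms C5'–C6' at an unhindered primary tosylate; both stereocentres lie away from the reacting carbons and are carried over from the chiral pool.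

Step 12
Reactants: 19 tert-butyldimethyl{[(2R,6S)-2,6,10-trimethylundec-9-en-1-yl]oxy}silane
Product: 20 (2R,6S)-2,6,10-trimethylundec-9-en-1-ol
Conditions: Bu4NF (1.2 equiv), THF, rt
Reagents that add atoms: none
Why: Fluoride-mediated cleavage of the alkyl silyl ether, to which the alkene and both stereocentres are inert.

Step 13
Reactants: 20 (2R,6S)-2,6,10-trimethylundec-9-en-1-ol
Product: 21 (2R,6S)-1-bromo-2,6,10-trimethylundec-9-ene
Conditions: CBr4 (1.2 equiv), PPh3 (1.3 equiv), CH2Cl2, 0 °C
Reagents that add atoms: tetrabromomethane, BrC(Br)(Br)Br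
Why: Appel bromination converts the primary alcohol into the bromide by SN2 displacement under neutral, acid-free conditions, so neither the trisubstituted alkene nor the adjacent stereocentre is affected.

Step 14
Reactants: 21 (2R,6S)-1-bromo-2,6,10-trimethylundec-9-ene, 13 2-{(2S)-2,8-dimethyl-6-[(triisopropylsilyl)oxy]chroman-2-yl}ethyl 4-methylbenzenesulfonate
Product: 23 triisopropyl({(2R)-2,8-dimethyl-2-[(4R,8S)-4,8,12-trimethyltridec-11-en-1-yl]chroman-6-yl}oxy)silane, via alkenyl Grignard reagent 22 (not isolated)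
Conditions: 21 (1.8 equiv), Mg turnings (I2 cat.), THF, reflux; then 13, Li2CuCl4 (5 mol %), THF, −78 °C → rt
Reagents that add atoms: none
Why: Copper-catalysed alkyl–alkyl coupling of a primary Grignard reagent with a primary tosylate (Fouquet–Schlosser type) forms C2'–C3' two carbons away from the quaternary C2; the aryl silyl ether and the alkene are inert to the Grignard reagent and no stereocentre is touched.

Step 15
Reactants: 23 triisopropyl({(2R)-2,8-dimethyl-2-[(4R,8S)-4,8,12-trimethyltridec-11-en-1-yl]chroman-6-yl}oxy)silane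
Product: 24 (2R)-2,8-dimethyl-2-[(4R,8S)-4,8,12-trimethyltridec-11-en-1-yl]chroman-6-ol (target)
Conditions: Bu4NF (1.2 equiv), AcOH (1.2 equiv), THF, 0 °C → rt
Reagents that add atoms: none
Why: Fluoride cleavage of the aryl silyl ether, buffered with acetic acid so that the electron-rich phenol is not exposed as an oxidation-prone phenoxide; the alkene and all three stereocentres are unaffected.

**Compound list**

1 | 2-methylhydroquinone | Cc1cc(O)ccc1O | starting material
2 | 2-methyl-4-[(triisopropylsilyl)oxy]phenol | Cc1cc(O[Si](C(C)C)(C(C)C)C(C)C)ccc1O | intermediate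
3 | 2-hydroxy-3-methyl-5-[(triisopropylsilyl)oxy]benzaldehyde | Cc1cc(O[Si](C(C)C)(C(C)C)C(C)C)cc(C=O)c1O | intermediate
4 | (E)-4-{2-hydroxy-3-methyl-5-[(triisopropylsilyl)oxy]phenyl}but-3-en-2-one | CC(=O)/C=C/c1cc(O[Si](C(C)C)(C(C)C)C(C)C)cc(C)c1O | intermediate
5 | 4-{2-hydroxy-3-methyl-5-[(triisopropylsilyl)oxy]phenyl}butan-2-one | CC(=O)CCc1cc(O[Si](C(C)C)(C(C)C)C(C)C)cc(C)c1O | intermediate
6 | 2-methyl-6-(3-methylbut-3-en-1-yl)-4-[(triisopropylsilyl)oxy]phenol | C=C(C)CCc1cc(O[Si](C(C)C)(C(C)C)C(C)C)cc(C)c1O | intermediate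
7 | carbon monoxide | [C-]#[O+] | starting material
8 | methanol | CO | starting material
9 | {[(2S)-2,8-dimethyl-6-(triisopropylsilyloxy)chroman-2-yl]methyl}palladium trifluoroacetate (divalent palladium; BOXAX ligand on Pd not drawn) | Cc1cc(O[Si](C(C)C)(C(C)C)C(C)C)cc2c1O[C@](C)(C[Pd]OC(=O)C(F)(F)F)CC2 | intermediate (not isolated)
10 | {2-[(2S)-2,8-dimethyl-6-(triisopropylsilyloxy)chroman-2-yl]acetyl}palladium trifluoroacetate (divalent palladium; BOXAX ligand on Pd not drawn) | Cc1cc(O[Si](C(C)C)(C(C)C)C(C)C)cc2c1O[C@](C)(CC(=O)[Pd]OC(=O)C(F)(F)F)CC2 | intermediate (not isolated)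
11 | methyl 2-{(2S)-2,8-dimethyl-6-[(triisopropylsilyl)oxy]chroman-2-yl}acetate | Cc1cc(O[Si](C(C)C)(C(C)C)C(C)C)cc2c1O[C@](C)(CC(=O)OC)CC2 | intermediate
12 | 2-{(2S)-2,8-dimethyl-6-[(triisopropylsilyl)oxy]chroman-2-yl}ethan-1-ol | Cc1cc(O[Si](C(C)C)(C(C)C)C(C)C)cc2c1O[C@](C)(CCO)CC2 | intermediate
13 | 2-{(2S)-2,8-dimethyl-6-[(triisopropylsilyl)oxy]chroman-2-yl}ethyl 4-methylbenzenesulfonate | Cc1cc(O[Si](C(C)C)(C(C)C)C(C)C)cc2c1O[C@](C)(CCOS(=O)(=O)c1ccc(C)cc1)CC2 | intermediate
14 | (R)-citronellol, (R)-3,7-dimethyloct-6-en-1-ol | CC(C)=CCC[C@@H](C)CCO | starting material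
15 | (R)-3,7-dimethyloct-6-en-1-yl 4-methylbenzenesulfonate | CC(C)=CCC[C@@H](C)CCOS(=O)(=O)c1ccc(C)cc1 | intermediate
16 | (S)-3-bromo-2-methylpropan-1-ol | BrC[C@@H](C)CO | starting material
17 | (S)-(3-bromo-2-methylpropoxy)(tert-butyl)dimethylsilane | BrC[C@@H](C)CO[Si](C)(C)C(C)(C)C | intermediate
18 | [(S)-3-(tert-butyldimethylsilyloxy)-2-methylpropyl]magnesium bromide | Br[Mg]C[C@@H](C)CO[Si](C)(C)C(C)(C)C | intermediate (not isolated)
19 | tert-butyldimethyl{[(2R,6S)-2,6,10-trimethylundec-9-en-1-yl]oxy}silane | CC(C)=CCC[C@@H](C)CCC[C@@H](C)CO[Si](C)(C)C(C)(C)C | intermediate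
20 | (2R,6S)-2,6,10-trimethylundec-9-en-1-ol | CC(C)=CCC[C@@H](C)CCC[C@@H](C)CO | intermediate
21 | (2R,6S)-1-bromo-2,6,10-trimethylundec-9-ene | CC(C)=CCC[C@@H](C)CCC[C@@H](C)CBr | intermediate
22 | [(2R,6S)-2,6,10-trimethylundec-9-en-1-yl]magnesium bromide | CC(C)=CCC[C@@H](C)CCC[C@@H](C)C[Mg]Br | intermediate (not isolated)
23 | triisopropyl({(2R)-2,8-dimethyl-2-[(4R,8S)-4,8,12-trimethyltridec-11-en-1-yl]chroman-6-yl}oxy)silane | CC(C)=CCC[C@@H](C)CCC[C@@H](C)CCC[C@]1(C)CCc2cc(O[Si](C(C)C)(C(C)C)C(C)C)cc(C)c2O1 | intermediate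
24 | (2R)-2,8-dimethyl-2-[(4R,8S)-4,8,12-trimethyltridec-11-en-1-yl]chroman-6-ol | CC(C)=CCC[C@@H](C)CCC[C@@H](C)CCC[C@]1(C)CCc2cc(O)cc(C)c2O1 | target

**Step count**

Total: 15 steps. Longest linear sequence: 10 steps (steps 1–8, 14 and 15, from 2-methylhydroquinone).

**Steps most likely to fail, with fallbacks**

1. Step 6. Enantioface discrimination in the oxypalladation may be insufficient, or the electron-rich phenol may be degraded by the quinone oxidant before it cyclises. The fallback sets out from ketone 5 and returns at alcohol 12; it replaces catalyst control by classical resolution and uses no palladium. Ketone 5 is treated with trimethyl phosphonoacetate and NaH (THF, 0 °C → reflux). Horner–Wadsworth–Emmons olefination should give, as its phenoxide, methyl 5-{2-hydroxy-3-methyl-5-[(triisopropylsilyl)oxy]phenyl}-3-methylpent-2-enoate F1, which should close in the same flask by intramolecular oxa-Michael addition to racemic methyl 2-{2,8-dimethyl-6-[(triisopropylsilyl)oxy]chroman-2-yl}acetate F2. Saponification (LiOH, THF/H2O, rt, or Me3SnOH in 1,2-dichloroethane if the aryl silyl ether proves labile) gives racemic 2-{2,8-dimethyl-6-[(triisopropylsilyl)oxy]chroman-2-yl}acetic acid F3. Fractional crystallisation with (S)-1-phenylethylamine should give (S)-1-phenylethylammonium 2-{(2S)-2,8-dimethyl-6-[(triisopropylsilyl)oxy]chroman-2-yl}acetate F4; the enantiomeric amine is taken if the less soluble salt carries the other acid. Acidification frees 2-{(2S)-2,8-dimethyl-6-[(triisopropylsilyl)oxy]chroman-2-yl}acetic acid F5, while 2-{(2R)-2,8-dimethyl-6-[(triisopropylsilyl)oxy]chroman-2-yl}acetic acid F6 stays in the mother liquor. Reduction of F5 with BH3·THF gives alcohol 12.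

2. Step 14. Displacement at the tosylate may be slow and lose out to homocoupling or reduction of the Grignard reagent, or magnesium insertion into the β-branched bromide may be incomplete. The fallback sets out from tosylate 13 and bromide 21 and returns at silyl ether 23; it replaces the Grignard coupling by sulfone carbanion alkylation. Tosylate 13 is converted with NaI (acetone, reflux) into {[(2S)-2-(2-iodoethyl)-2,8-dimethylchroman-6-yl]oxy}triisopropylsilane F7. Bromide 21 is converted with PhSO2Na (Bu4NI cat., DMF, 60 °C) into {[(2R,6S)-2,6,10-trimethylundec-9-en-1-yl]sulfonyl}benzene F8. Deprotonation of F8 (n-BuLi, THF/DMPU, −78 °C) and alkylation with F7 should give the 3'-(phenylsulfonyl) derivative of silyl ether 23 F9, as both C3' epimers. Reductive desulfonylation (Na(Hg), Na2HPO4, MeOH/THF, −20 °C) removes the sulfonyl group and the temporary C3' centre and gives 23.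

3. Step 5. Methylenation may stall because the phenoxide and its cyclic hemiketal mask the ketone, or because the ylide enolises it. The fallback sets out from phenol 2 and returns at phenol 6; it builds the side chain through an ortho-quinone methide instead of a carbonyl olefination. Phenol 2 is aminomethylated at its only free ortho position with dimethylmethylideneammonium iodide (K2CO3, CH2Cl2, rt) to 2-[(dimethylamino)methyl]-6-methyl-4-[(triisopropylsilyl)oxy]phenol F10. MeI (Et2O, rt) quaternises this to {2-hydroxy-3-methyl-5-[(triisopropylsilyl)oxy]benzyl}trimethylammonium iodide F11. 2-Methylallylmagnesium chloride (3 equiv, THF, −78 °C → rt) should deprotonate the phenol and expel trimethylamine to give 2-methyl-6-methylidene-4-[(triisopropylsilyl)oxy]cyclohexa-2,4-dien-1-one F12, then add to its exocyclic carbon to give phenol 6 directly.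

**Further compounds**

F1 | step 6 | methyl 5-{2-hydroxy-3-methyl-5-[(triisopropylsilyl)oxy]phenyl}-3-methylpent-2-enoate (E/Z mixture) | COC(=O)C=C(C)CCc1cc(O[Si](C(C)C)(C(C)C)C(C)C)cc(C)c1O
F2 | step 6 | racemic methyl 2-{2,8-dimethyl-6-[(triisopropylsilyl)oxy]chroman-2-yl}acetate | Cc1cc(O[Si](C(C)C)(C(C)C)C(C)C)cc2c1OC(C)(CC(=O)OC)CC2
F3 | step 6 | racemic 2-{2,8-dimethyl-6-[(triisopropylsilyl)oxy]chroman-2-yl}acetic acid | Cc1cc(O[Si](C(C)C)(C(C)C)C(C)C)cc2c1OC(C)(CC(=O)O)CC2
F4 | step 6 | (S)-1-phenylethylammonium 2-{(2S)-2,8-dimethyl-6-[(triisopropylsilyl)oxy]chroman-2-yl}acetate | Cc1cc(O[Si](C(C)C)(C(C)C)C(C)C)cc2c1O[C@](C)(CC(=O)[O-])CC2.C[C@H]([NH3+])c1ccccc1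
F5 | step 6 | 2-{(2S)-2,8-dimethyl-6-[(triisopropylsilyl)oxy]chroman-2-yl}acetic acid | Cc1cc(O[Si](C(C)C)(C(C)C)C(C)C)cc2c1O[C@](C)(CC(=O)O)CC2
F6 | step 6 | 2-{(2R)-2,8-dimethyl-6-[(triisopropylsilyl)oxy]chroman-2-yl}acetic acid | Cc1cc(O[Si](C(C)C)(C(C)C)C(C)C)cc2c1O[C@@](C)(CC(=O)O)CC2
F7 | step 14 | {[(2S)-2-(2-iodoethyl)-2,8-dimethylchroman-6-yl]oxy}triisopropylsilane | Cc1cc(O[Si](C(C)C)(C(C)C)C(C)C)cc2c1O[C@](C)(CCI)CC2
F8 | step 14 | {[(2R,6S)-2,6,10-trimethylundec-9-en-1-yl]sulfonyl}benzene | CC(C)=CCC[C@@H](C)CCC[C@@H](C)CS(=O)(=O)c1ccccc1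
F9 | step 14 | 3'-(phenylsulfonyl) derivative of silyl ether 23 (both C3' epimers) | CC(C)=CCC[C@@H](C)CCC[C@@H](C)C(CC[C@]1(C)CCc2cc(O[Si](C(C)C)(C(C)C)C(C)C)cc(C)c2O1)S(=O)(=O)c1ccccc1
F10 | step 5 | 2-[(dimethylamino)methyl]-6-methyl-4-[(triisopropylsilyl)oxy]phenol | CN(C)Cc1cc(O[Si](C(C)C)(C(C)C)C(C)C)cc(C)c1O
F11 | step 5 | {2-hydroxy-3-methyl-5-[(triisopropylsilyl)oxy]benzyl}trimethylammonium iodide | C[N+](C)(C)Cc1cc(O[Si](C(C)C)(C(C)C)C(C)C)cc(C)c1O.[I-]
F12 | step 5 | 2-methyl-6-methylidene-4-[(triisopropylsilyl)oxy]cyclohexa-2,4-dien-1-one | C=C1C=C(O[Si](C(C)C)(C(C)C)C(C)C)C=C(C)C1=O
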